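**Retrosynthetic overview**
1. Target 32 is a (2R,3R)-dihydroflavonol; the last step removes four MOM ethers and a mixed ketal on O3 from 31.
2. Ring C is closed last: O1–C8a and C4–C4a are made together by annulating aryne 28 (ring A, C4a≡C8a) with β-oxido lactone 29, an O1–C2–C3–C4 unit that already carries ring B and both stereocentres.
3. Enabling feature: in ring A the C4a/C8a pair has an oxygen neighbour only at C5, so the 3-alkoxy aryne takes oxygen at C8a and leaves the carbanion at C4a. In ring C, O1 and C4 are 1,4-related and C3 bears OH, so C2–C3–C4 is a glycolate aldol unit. Its butane-2,3-diacetal (BDA) lactone is a temporary ring that sets the anti stereochemistry, masks O3 and activates C4.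
4. Aryne precursor 11 comes from resorcinol (MOM, prenylation, C–H borylation/oxidation, bromination, retro-Brook/triflation); aldehyde 18 from 2,4-dihydroxybenzaldehyde (MOM, α-amino-alkoxide-directed lithiation/geranylation); BDA glycolate 24 from (S)-3-chloropropane-1,2-diol.
5. Ring order: rings A and B are bought as resorcinol and 2,4-dihydroxybenzaldehyde; the dioxanone ring is built (step 8), used (step 11) and opened (step 12); ring C forms in step 12.

Key step: step 12

Remark: flavonoid numbering is used (O1, C2, C3, C4, C4a, C5 to C8, C8a; ring B primed); it is assumed that hemiketal alkoxide 30 gives up methanol on the acetic acid quench, so that O3 of 31 carries a 2-methoxy-3-oxobutan-2-yl mixed ketal.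

**Route**

Step 1
Reactants: 1 resorcinol
Product: 2 1,3-bis(methoxymethoxy)benzene
Conditions: NaH, MOMCl, DMF, 0 °C → rt
Reagents that add atoms: chloromethyl methyl ether COCCl
Why: Double Williamson-type O-alkylation of the resorcinol dianion should give the bis-MOM ether, which protects the phenols and directs the later lithiation.

Step 2
Reactants: 2 1,3-bis(methoxymethoxy)benzene; 3 prenyl bromide (1-bromo-3-methylbut-2-ene)
Product: 5 1,3-bis(methoxymethoxy)-2-(3-methylbut-2-en-1-yl)benzene, via aryllithium 4 (not isolated)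
Conditions: n-BuLi, THF, 0 °C → rt; then CuI (10 mol%), 3, –78 °C → rt
Reagents that add atoms: none
Why: Directed ortho-metalation should occur at C2 between the two OMOM groups, and copper-catalysed SN2 allylation of the aryllithium should give the linear prenyl arene.

Step 3
Reactants: 5 1,3-bis(methoxymethoxy)-2-(3-methylbut-2-en-1-yl)benzene
Product: 7 3,5-bis(methoxymethoxy)-4-(3-methylbut-2-en-1-yl)phenol, via aryl pinacol boronate 6 (not isolated)
Conditions: [Ir(OMe)(cod)]2 (cat.), 4,4'-di-tert-butyl-2,2'-bipyridine (cat.), B2pin2, THF, 60 °C; then aq. H2O2, NaOH, 0 °C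
Reagents that add atoms: hydrogen peroxide OO
Why: Iridium-catalysed aromatic C–H borylation is sterically controlled and should borylate the only ring position without an ortho substituent (para to the prenyl group), and basic peroxide oxidation of the C–B bond should then give the phenol without touching the trisubstituted alkene.

Step 4
Reactants: 7 3,5-bis(methoxymethoxy)-4-(3-methylbut-2-en-1-yl)phenol
Product: 8 2-bromo-3,5-bis(methoxymethoxy)-4-(3-methylbut-2-en-1-yl)phenol
Conditions: NBS (1.0 equiv), CH2Cl2, –78 °C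
Reagents that add atoms: N-bromosuccinimide O=C1CCC(=O)N1Br
Why: Electrophilic aromatic bromination of the very electron-rich phenol should be much faster than attack on the alkene at –78 °C, and the two free ring positions are equivalent (both ortho to OH), so one monobromide is expected.

Step 5
Reactants: 8 2-bromo-3,5-bis(methoxymethoxy)-4-(3-methylbut-2-en-1-yl)phenol
Product: 11 3,5-bis(methoxymethoxy)-4-(3-methylbut-2-en-1-yl)-2-(trimethylsilyl)phenyl trifluoromethanesulfonate, via silyl ether 9 (not isolated), via lithium phenolate 10 (not isolated)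
Conditions: (Me3Si)2NH, THF, 65 °C, then evaporation; n-BuLi, THF, –78 °C; then Tf2O, –78 °C
Reagents that add atoms: hexamethyldisilazane C[Si](C)(C)N[Si](C)(C)C; trifluoromethanesulfonic anhydride O=S(=O)(OS(=O)(=O)C(F)(F)F)C(F)(F)F
Why: O-silylation, bromine–lithium exchange and anionic 1,3 O→C silyl shift (retro-Brook rearrangement) should place SiMe3 ortho to the phenolate, which is triflated in the same flask to give the ortho-silylaryl triflate.

Step 6
Reactants: 12 2,4-dihydroxybenzaldehyde
Product: 13 2,4-bis(methoxymethoxy)benzaldehyde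
Conditions: NaH, MOMCl, DMF, 0 °C → rt
Reagents that add atoms: chloromethyl methyl ether COCCl
Why: Double Williamson-type O-alkylation of the dianion of the non-enolisable hydroxybenzaldehyde should give the bis-MOM ether, which places the two directing groups on either side of C3.

Step 7
Reactants: 13 2,4-bis(methoxymethoxy)benzaldehyde; 14 geranyl bromide ((2E)-1-bromo-3,7-dimethylocta-2,6-diene)
Product: 18 3-[(2E)-3,7-dimethylocta-2,6-dien-1-yl]-2,4-bis(methoxymethoxy)benzaldehyde, via amino alkoxide 15 (not isolated), via aryllithium 16 (not isolated), via geranylated amino alkoxide 17 (not isolated)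
Conditions: N-methylpiperazine, n-BuLi, THF, –20 °C; then 13; then n-BuLi, –20 → 0 °C; then CuI (10 mol%), 14, –78 °C → rt; then AcOH, H2O
Reagents that add atoms: none
Why: In this directed ortho-metalation of an aldehyde masked in situ as its lithium α-amino alkoxide (Comins' method), the weakly directing N-methylpiperazine adduct should leave n-BuLi to deprotonate C3 between the two OMOM groups, copper-catalysed SN2 allylation should install the geranyl chain with the E double bond unchanged, and the aqueous acid quench should release the aldehyde.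

Step 8
Reactants: 19 (S)-3-chloropropane-1,2-diol; 20 butane-2,3-dione
Product: 21 (2S,5S,6S)-2-(chloromethyl)-5,6-dimethoxy-5,6-dimethyl-1,4-dioxane
Conditions: HC(OMe)3, camphorsulfonic acid (cat.), MeOH, reflux
Reagents that add atoms: trimethyl orthoformate COC(OC)OC
Why: Acid-catalysed butane-2,3-diacetal formation under thermodynamic control should put both OMe groups axial (anomeric effect) and the chloromethyl group equatorial, so the one stereocentre of the diol fixes both acetal centres.

Step 9
Reactants: 21 (2S,5S,6S)-2-(chloromethyl)-5,6-dimethoxy-5,6-dimethyl-1,4-dioxane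
Product: 22 (2S,3S)-2,3-dimethoxy-2,3-dimethyl-5-methylidene-1,4-dioxane
Conditions: KOtBu, THF, reflux
Reagents that add atoms: none
Why: E2 dehydrochlorination should give the exocyclic enol ether, leaving the two acetal centres as the only stereochemical information.

Step 10
Reactants: 22 (2S,3S)-2,3-dimethoxy-2,3-dimethyl-5-methylidene-1,4-dioxane
Product: 24 (5S,6S)-5,6-dimethoxy-5,6-dimethyl-1,4-dioxan-2-one, via secondary ozonide 23 (not isolated)
Conditions: O3, CH2Cl2, –78 °C; then Me2S, –78 °C → rt
Reagents that add atoms: ozone [O-][O+]=O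
Why: Ozonolysis of the enol ether double bond with reductive work-up should give the lactone, the BDA-protected glycolic acid.

Step 11
Reactants: 24 (5S,6S)-5,6-dimethoxy-5,6-dimethyl-1,4-dioxan-2-one; 18 3-[(2E)-3,7-dimethylocta-2,6-dien-1-yl]-2,4-bis(methoxymethoxy)benzaldehyde
Product: 27 (3R,5S,6S)-3-[(R)-{3-[(2E)-3,7-dimethylocta-2,6-dien-1-yl]-2,4-bis(methoxymethoxy)phenyl}(trimethylsilyloxy)methyl]-5,6-dimethoxy-5,6-dimethyl-1,4-dioxan-2-one, via lithium enolate 25 (not isolated), via lithium aldolate 26 (not isolated)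
Conditions: LiN(SiMe3)2, THF, –78 °C; then 18, –78 °C; then Me3SiCl, –78 → –20 °C
Reagents that add atoms: chlorotrimethylsilane C[Si](C)(C)Cl
Why: In this anti-selective glycolate aldol addition the lithium enolate should be attacked on the face opposite to the axial OMe at C5 (setting C3 as R), its ring-fixed E(O) geometry should give the anti (R) carbinol through a chair Zimmerman–Traxler transition state, and silylation at low temperature should trap the aldolate before retro-aldol.

Step 12
Reactants: 11 3,5-bis(methoxymethoxy)-4-(3-methylbut-2-en-1-yl)-2-(trimethylsilyl)phenyl trifluoromethanesulfonate; 27 the silylated anti aldol adduct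
Product: 31 (2R,3R)-2-{3-[(2E)-3,7-dimethylocta-2,6-dien-1-yl]-2,4-bis(methoxymethoxy)phenyl}-3-{[(2S)-2-methoxy-3-oxobutan-2-yl]oxy}-5,7-bis(methoxymethoxy)-6-(3-methylbut-2-en-1-yl)-2,3-dihydro-4H-chromen-4-one, via aryne 28 (not isolated), via caesium alkoxide 29 (not isolated), via hemiketal alkoxide 30 (not isolated)
Conditions: 11 (1.5 equiv), CsF, 18-crown-6, THF, 0 °C → rt; then AcOH, 0 °C
Reagents that add atoms: none
Why: Proposed new method: fluoride removes SiMe3 from both partners, giving aryne 28 (1,2-elimination of triflate) and the proton-free alkoxide 29; the alkoxide adds to the aryne carbon that becomes C8a, and the aryl anion left at C4a attacks the lactone carbonyl and expels the ketal oxygen, so that O1–C8a and C4–C4a form in one operation and the dioxanone opens to 30, which loses methanol on quench. The closest known reactions are the fluoride-induced annulation of arynes by methyl salicylates to xanthones (O-arylation, then attack of the aryl anion on the ester) and the insertion of arynes into the N–C(O) bond of β-lactams; new here are an aliphatic alkoxide as nucleophile and a lactone as acyl donor. Ring C is closed by intermolecular O-arylation followed by a 6-exo-trig acyl substitution. No stereocentre is created: C2 and C3 are carried over from 27 with all four bonds intact, so the (2R,3R) trans relationship is that of the anti aldol and is also the preferred diequatorial arrangement. The step needs regioselective addition to the aryne, which the C5 OMOM group should secure (3-alkoxy arynes take nucleophiles at the carbon meta to oxygen and C8a is also the less hindered terminus), and it needs acylation to outrun protonation of the aryl anion, which the silyl-masked alkoxide, the aprotic medium and the six-membered transition state to an activated lactone should secure.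

Step 13
Reactants: 31 the protected dihydroflavonol
Product: 32 (2R,3R)-2-{3-[(2E)-3,7-dimethylocta-2,6-dien-1-yl]-2,4-dihydroxyphenyl}-3,5,7-trihydroxy-6-(3-methylbut-2-en-1-yl)-2,3-dihydro-4H-chromen-4-one (CNP0166115.1)
Conditions: HCl (cat.), MeOH, 0 °C → rt
Reagents that add atoms: none
Why: Acid-catalysed acetal solvolysis in methanol should remove the four phenolic MOM groups and the mixed ketal on O3 under conditions mild enough that the ortho-prenyl and ortho-geranyl phenols do not cyclise and the trans C2/C3 centres are not epimerised.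

**Compound list**
1 | resorcinol | Oc1cccc(O)c1 | starting material
2 | 1,3-bis(methoxymethoxy)benzene | COCOc1cccc(OCOC)c1 | intermediate
3 | prenyl bromide (1-bromo-3-methylbut-2-ene) | CC(C)=CCBr | starting material
4 | [2,6-bis(methoxymethoxy)phenyl]lithium | [Li]c1c(OCOC)cccc1OCOC | intermediate
5 | 1,3-bis(methoxymethoxy)-2-(3-methylbut-2-en-1-yl)benzene | CC(C)=CCc1c(OCOC)cccc1OCOC | intermediate
6 | 2-[3,5-bis(methoxymethoxy)-4-(3-methylbut-2-en-1-yl)phenyl]-4,4,5,5-tetramethyl-1,3,2-dioxaborolane | CC(C)=CCc1c(OCOC)cc(B2OC(C)(C)C(C)(C)O2)cc1OCOC | intermediate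
7 | 3,5-bis(methoxymethoxy)-4-(3-methylbut-2-en-1-yl)phenol | CC(C)=CCc1c(OCOC)cc(O)cc1OCOC | intermediate
8 | 2-bromo-3,5-bis(methoxymethoxy)-4-(3-methylbut-2-en-1-yl)phenol | CC(C)=CCc1c(OCOC)cc(O)c(Br)c1OCOC | intermediate
9 | [2-bromo-3,5-bis(methoxymethoxy)-4-(3-methylbut-2-en-1-yl)phenoxy]trimethylsilane | CC(C)=CCc1c(OCOC)cc(O[Si](C)(C)C)c(Br)c1OCOC | intermediate
10 | lithium 3,5-bis(methoxymethoxy)-4-(3-methylbut-2-en-1-yl)-2-(trimethylsilyl)phenolate | [Li+].CC(C)=CCc1c(OCOC)cc([O-])c([Si](C)(C)C)c1OCOC | intermediate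
11 | 3,5-bis(methoxymethoxy)-4-(3-methylbut-2-en-1-yl)-2-(trimethylsilyl)phenyl trifluoromethanesulfonate | CC(C)=CCc1c(OCOC)cc(OS(=O)(=O)C(F)(F)F)c([Si](C)(C)C)c1OCOC | intermediate
12 | 2,4-dihydroxybenzaldehyde | O=Cc1ccc(O)cc1O | starting material
13 | 2,4-bis(methoxymethoxy)benzaldehyde | COCOc1ccc(C=O)c(OCOC)c1 | intermediate
14 | geranyl bromide ((2E)-1-bromo-3,7-dimethylocta-2,6-diene) | CC(C)=CCC/C(C)=C/CBr | starting material
15 | lithium [2,4-bis(methoxymethoxy)phenyl](4-methylpiperazin-1-yl)methanolate (aminal carbon racemic) | COCOc1ccc(C([O-])N2CCN(C)CC2)c(OCOC)c1.[Li+] | intermediate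
16 | lithium [3-lithio-2,4-bis(methoxymethoxy)phenyl](4-methylpiperazin-1-yl)methanolate | [Li]c1c(OCOC)ccc(C([O-])N2CCN(C)CC2)c1OCOC.[Li+] | intermediate
17 | lithium {3-[(2E)-3,7-dimethylocta-2,6-dien-1-yl]-2,4-bis(methoxymethoxy)phenyl}(4-methylpiperazin-1-yl)methanolate | CC(C)=CCC/C(C)=C/Cc1c(OCOC)ccc(C([O-])N2CCN(C)CC2)c1OCOC.[Li+] | intermediate
18 | 3-[(2E)-3,7-dimethylocta-2,6-dien-1-yl]-2,4-bis(methoxymethoxy)benzaldehyde | CC(C)=CCC/C(C)=C/Cc1c(OCOC)ccc(C=O)c1OCOC | intermediate
19 | (S)-3-chloropropane-1,2-diol | OC[C@H](O)CCl | starting material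
20 | butane-2,3-dione | CC(=O)C(C)=O | starting material
21 | (2S,5S,6S)-2-(chloromethyl)-5,6-dimethoxy-5,6-dimethyl-1,4-dioxane | ClC[C@@H]1CO[C@](C)(OC)[C@@](C)(OC)O1 | intermediate
22 | (2S,3S)-2,3-dimethoxy-2,3-dimethyl-5-methylidene-1,4-dioxane | C=C1CO[C@](C)(OC)[C@@](C)(OC)O1 | intermediate
23 | secondary ozonide of 22 (spiro-1,2,4-trioxolane, spiro centre undefined) | C1OOC2(O1)CO[C@](C)(OC)[C@@](C)(OC)O2 | intermediate
24 | (5S,6S)-5,6-dimethoxy-5,6-dimethyl-1,4-dioxan-2-one | O=C1CO[C@](C)(OC)[C@@](C)(OC)O1 | intermediate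
25 | lithium enolate of 24 | [Li+].[O-]C1=CO[C@](C)(OC)[C@@](C)(OC)O1 | intermediate
26 | lithium aldolate, (3R) at the dioxanone and (R) at the carbinol carbon | CC(C)=CCC/C(C)=C/Cc1c(OCOC)ccc([C@@H]([O-])[C@H]2O[C@](C)(OC)[C@@](C)(OC)OC2=O)c1OCOC.[Li+] | intermediate
27 | (3R,5S,6S)-3-[(R)-{3-[(2E)-3,7-dimethylocta-2,6-dien-1-yl]-2,4-bis(methoxymethoxy)phenyl}(trimethylsilyloxy)methyl]-5,6-dimethoxy-5,6-dimethyl-1,4-dioxan-2-one | CC(C)=CCC/C(C)=C/Cc1c(OCOC)ccc([C@@H](O[Si](C)(C)C)[C@H]2O[C@](C)(OC)[C@@](C)(OC)OC2=O)c1OCOC | intermediate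
28 | 1,2-didehydro-3,5-bis(methoxymethoxy)-4-(3-methylbut-2-en-1-yl)benzene (aryne) | CC(C)=CCC1=C(OCOC)C#CC=C1OCOC | intermediate
29 | caesium alkoxide from 27 | CC(C)=CCC/C(C)=C/Cc1c(OCOC)ccc([C@@H]([O-])[C@H]2O[C@](C)(OC)[C@@](C)(OC)OC2=O)c1OCOC.[Cs+] | intermediate
30 | ring-opened hemiketal caesium alkoxide, (2R,3R) chromanone core | CC(C)=CCC/C(C)=C/Cc1c(OCOC)ccc([C@H]2Oc3cc(OCOC)c(CC=C(C)C)c(OCOC)c3C(=O)[C@@H]2O[C@](C)(OC)[C@@](C)(OC)[O-])c1OCOC.[Cs+] | intermediate
31 | (2R,3R)-2-{3-[(2E)-3,7-dimethylocta-2,6-dien-1-yl]-2,4-bis(methoxymethoxy)phenyl}-3-{[(2S)-2-methoxy-3-oxobutan-2-yl]oxy}-5,7-bis(methoxymethoxy)-6-(3-methylbut-2-en-1-yl)-2,3-dihydro-4H-chromen-4-one | CC(C)=CCC/C(C)=C/Cc1c(OCOC)ccc([C@H]2Oc3cc(OCOC)c(CC=C(C)C)c(OCOC)c3C(=O)[C@@H]2O[C@](C)(OC)C(C)=O)c1OCOC | intermediate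
32 | (2R,3R)-2-{3-[(2E)-3,7-dimethylocta-2,6-dien-1-yl]-2,4-dihydroxyphenyl}-3,5,7-trihydroxy-6-(3-methylbut-2-en-1-yl)-2,3-dihydro-4H-chromen-4-one | CC(C)=CCC/C(C)=C/Cc1c(O)ccc([C@H]2Oc3cc(O)c(CC=C(C)C)c(O)c3C(=O)[C@@H]2O)c1O | target

**Step count and risks**

Total: 13 steps. Longest linear sequence: 7 steps (1 → 2 → 5 → 7 → 8 → 11 → 31 → 32; steps 1, 2, 3, 4, 5, 12, 13).

1. Step 12 (proposed new method). What may go wrong: the aryl anion is protonated before it acylates (for example by C3–H through a six-membered transition state), the alkoxide fragments by retro-aldol before it meets the aryne, or addition to the aryne is not regioselective. The fallback keeps the aryne and the simultaneous formation of both bonds but uses known chemistry; it sets out from 11 (with 18) and rejoins the route at 32. Triflate 11 is heated with acetic acid and CsF in THF at 125 °C, the known intermolecular C–O addition of carboxylic acids to arynes with acyl migration, which should give the ortho-hydroxyaryl ketone F1. Claisen–Schmidt condensation of F1 with aldehyde 18 (KOH, EtOH) should give the 2'-hydroxychalcone F2, and silylation (TBSOTf, 2,6-lutidine) its silyl ether F3. Julia–Colonna epoxidation (poly-L-leucine, urea–H2O2, DBU, THF) should give the (2R,3S)-epoxide F4. Buffered desilylation (TBAF, AcOH) frees phenol F5, which should close ring C in the same flask by 6-endo opening of the epoxide at the benzylic carbon with inversion, giving the trans dihydroflavonol tetra-MOM ether F6. F6 is deprotected under the conditions of step 13 to give 32.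

2. Step 11. What may go wrong: poor anti/syn selectivity at the carbinol centre with the hindered, electron-rich aldehyde, or retro-aldol equilibration before the silyl trap. The fallback corrects the carbinol centre by oxidation and reagent-controlled reduction; it sets out from 27 (as the mixture of carbinol epimers) and returns to 27. The silyl group is removed (citric acid, MeOH) to give alcohol F7, which is oxidised (Dess–Martin periodinane, NaHCO3) to the β-keto lactone F8; C3 should stay R there because the aroyl group remains equatorial and anti to the axial OMe. Noyori asymmetric transfer hydrogenation (RuCl[(S,S)-TsDPEN](p-cymene), HCO2H/Et3N) should return F7 as the single (R)-carbinol, and Me3SiCl/imidazole regenerates 27.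

3. Step 3. What may go wrong: hydroboration or isomerisation of the prenyl alkene by the iridium boryl/pinacolborane system, or incomplete steric control of the borylation site. The fallback introduces the alkene only after the C–H functionalisation; it sets out from 2 and returns at 7. The same borylation applied to 2 should give boronate F9 at C5, and peroxide oxidation the phenol F10; TIPSCl/imidazole gives the silyl ether F11. n-BuLi should lithiate between the two OMOM groups, because the bulky, non-coordinating OTIPS group keeps the base from its own ortho positions, giving aryllithium F12. Prenylation with 3 (CuI cat.) should give F13, and TBAF then releases phenol 7.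

**Further compounds**
F1 | step 12 | 1-[6-hydroxy-2,4-bis(methoxymethoxy)-3-(3-methylbut-2-en-1-yl)phenyl]ethan-1-one | CC(=O)c1c(O)cc(OCOC)c(CC=C(C)C)c1OCOC
F2 | step 12 | (2E)-3-{3-[(2E)-3,7-dimethylocta-2,6-dien-1-yl]-2,4-bis(methoxymethoxy)phenyl}-1-[6-hydroxy-2,4-bis(methoxymethoxy)-3-(3-methylbut-2-en-1-yl)phenyl]prop-2-en-1-one | CC(C)=CCC/C(C)=C/Cc1c(OCOC)ccc(/C=C/C(=O)c2c(O)cc(OCOC)c(CC=C(C)C)c2OCOC)c1OCOC
F3 | step 12 | tert-butyldimethylsilyl ether of F2 at the 6-hydroxy group | CC(C)=CCC/C(C)=C/Cc1c(OCOC)ccc(/C=C/C(=O)c2c(O[Si](C)(C)C(C)(C)C)cc(OCOC)c(CC=C(C)C)c2OCOC)c1OCOC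
F4 | step 12 | (2R,3S)-trans-epoxide of F3 (oxirane C2 bears the aroyl group) | CC(C)=CCC/C(C)=C/Cc1c(OCOC)ccc([C@@H]2O[C@H]2C(=O)c3c(O[Si](C)(C)C(C)(C)C)cc(OCOC)c(CC=C(C)C)c3OCOC)c1OCOC
F5 | step 12 | free phenol from F4, (2R,3S)-epoxide, not isolated | CC(C)=CCC/C(C)=C/Cc1c(OCOC)ccc([C@@H]2O[C@H]2C(=O)c3c(O)cc(OCOC)c(CC=C(C)C)c3OCOC)c1OCOC
F6 | step 12 | (2R,3R)-2-{3-[(2E)-3,7-dimethylocta-2,6-dien-1-yl]-2,4-bis(methoxymethoxy)phenyl}-3-hydroxy-5,7-bis(methoxymethoxy)-6-(3-methylbut-2-en-1-yl)-2,3-dihydro-4H-chromen-4-one | CC(C)=CCC/C(C)=C/Cc1c(OCOC)ccc([C@H]2Oc3cc(OCOC)c(CC=C(C)C)c(OCOC)c3C(=O)[C@@H]2O)c1OCOC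
F7 | step 11 | (3R,5S,6S)-3-[(R)-{3-[(2E)-3,7-dimethylocta-2,6-dien-1-yl]-2,4-bis(methoxymethoxy)phenyl}(hydroxy)methyl]-5,6-dimethoxy-5,6-dimethyl-1,4-dioxan-2-one | CC(C)=CCC/C(C)=C/Cc1c(OCOC)ccc([C@@H](O)[C@H]2O[C@](C)(OC)[C@@](C)(OC)OC2=O)c1OCOC
F8 | step 11 | (3R,5S,6S)-3-{3-[(2E)-3,7-dimethylocta-2,6-dien-1-yl]-2,4-bis(methoxymethoxy)benzoyl}-5,6-dimethoxy-5,6-dimethyl-1,4-dioxan-2-one | CC(C)=CCC/C(C)=C/Cc1c(OCOC)ccc(C(=O)[C@H]2O[C@](C)(OC)[C@@](C)(OC)OC2=O)c1OCOC
F9 | step 3 | 2-[3,5-bis(methoxymethoxy)phenyl]-4,4,5,5-tetramethyl-1,3,2-dioxaborolane | COCOc1cc(OCOC)cc(B2OC(C)(C)C(C)(C)O2)c1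
F10 | step 3 | 3,5-bis(methoxymethoxy)phenol | COCOc1cc(O)cc(OCOC)c1
F11 | step 3 | [3,5-bis(methoxymethoxy)phenoxy]tri(propan-2-yl)silane | COCOc1cc(OCOC)cc(O[Si](C(C)C)(C(C)C)C(C)C)c1
F12 | step 3 | {2,6-bis(methoxymethoxy)-4-[tri(propan-2-yl)silyloxy]phenyl}lithium | [Li]c1c(OCOC)cc(O[Si](C(C)C)(C(C)C)C(C)C)cc1OCOC
F13 | step 3 | [3,5-bis(methoxymethoxy)-4-(3-methylbut-2-en-1-yl)phenoxy]tri(propan-2-yl)silane | CC(C)=CCc1c(OCOC)cc(O[Si](C(C)C)(C(C)C)C(C)C)cc1OCOC
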